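**Assumption:** briarane numbering of the target is used for every intermediate (ring A = C1, C10–C14 with Me-15 on C1 and Me-20 on C11; C16 on C5; C17–C19 with Me-18 for the lactone carbons), and (Z)-2-bromobut-2-enal, 4-(chloroacetyl)morpholine and tributyl(vinyl)stannane are taken as catalogue chemicals.

## Retrosynthetic overview

1. Last step: palladium-catalysed 1,4-butanoyloxy-lactonisation of the ten-membered diene acid 27 forms the C7–O lactone bond, the C4–O butanoate bond and the 5Z alkene in one operation.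
2. The ten-membered ring comes from ene–diene ring-closing metathesis (C6=C7) of triene 25. Ring order: ring A (from carvone), then the ten-membered ring, then the lactone.
3. C8 and C17 come from a chelation-controlled propanoate aldol on α-hydroxy vinyl ketone 19. C9–C10 comes from a [2,3]-Wittig shift of a C12 allyl ether made by Wharton transposition.
4. C2–C3 comes from a chelation-controlled vinylogous Mukaiyama aldol on keto aldehyde 3. The 14-acetate comes from Criegee rearrangement of the carvone isopropenyl group.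
5. Ring A with C1 and C14 comes from (S)-carvone by formylation and methylation.

## Route

Step 1
Reactants: 1 (S)-(+)-carvone
Product: 2 (5R)-6-(hydroxymethylidene)carvone
Conditions: NaH, HCO2Et, THF, 0 °C to rt; aq. HCl work-up
Reagents that add atoms: ethyl formate CCOC=O
Why: Claisen formylation at C6, the only α-CH2 of the enone, gives the enolised formyl ketone, so no stereocenter is fixed yet.

Step 2
Reactants: 2 (5R)-6-(hydroxymethylidene)carvone
Product: 3 (1R,6R)-1,3-dimethyl-2-oxo-6-(prop-1-en-2-yl)cyclohex-3-ene-1-carbaldehyde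
Conditions: K2CO3, MeI, acetone, 56 °C
Reagents that add atoms: iodomethane CI
Why: C-alkylation of the formyl-ketone enolate, with MeI entering anti to the neighbouring isopropenyl group, sets quaternary C1 with Me-15 trans to the future 14-oxygen.

Step 3
Reactants: 4 (Z)-2-bromobut-2-enal
Product: 5 [(2-bromobuta-1,3-dien-1-yl)oxy](tert-butyl)dimethylsilane
Conditions: TBSOTf, Et3N, Et2O, 0 °C
Reagents that add atoms: tert-butyldimethylsilyl trifluoromethanesulfonate CC(C)(C)[Si](C)(C)OS(=O)(=O)C(F)(F)F
Why: soft γ-enolisation and O-silylation of the enal gives the 1-silyloxydiene, whose C1=C2 geometry is lost later and does not matter.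

Step 4
Reactants: 3 keto aldehyde; 5 silyl dienol ether
Product: 6 (2Z,5R)-2-bromo-5-[(1R,6R)-1,3-dimethyl-2-oxo-6-(prop-1-en-2-yl)cyclohex-3-en-1-yl]-5-hydroxypent-2-enal
Conditions: TiCl4, CH2Cl2, −78 °C
Reagents that add atoms: none
Why: vinylogous Mukaiyama aldol under Cram-chelate control, in which TiCl4 bridges the aldehyde and C10 ketone oxygens and the γ-carbon attacks the aldehyde face flanked by Me-15 (away from C14 and its isopropenyl group), sets 2R and gives the enal with C3 trans to CHO.

Step 5
Reactants: 6 bromo enal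
Product: 7 diol, (5R,6R)-6-[(1R,3Z)-4-bromo-1,5-dihydroxypent-3-en-1-yl]-2,6-dimethyl-5-(prop-1-en-2-yl)cyclohex-2-en-1-one
Conditions: NaBH4, MeOH–CH2Cl2, −78 °C
Reagents that add atoms: none
Why: chemoselective 1,2-reduction of the aldehyde, since the neopentyl enone carbonyl is far slower at −78 °C.

Step 6
Reactants: 7 diol
Product: 8 epoxy ketone diol (11,12-epoxide on the Me-15 face, C10 ketone)
Conditions: t-BuOOH, DBU, CH2Cl2, 0 °C
Reagents that add atoms: tert-butyl hydroperoxide CC(C)(C)OO
Why: Weitz–Scheffer nucleophilic epoxidation in which the peroxide adds to C12 anti to the isopropenyl group, while DBU is too weak to form the C2 alkoxide and so cannot trigger a retro-aldol.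

Step 7
Reactants: 8 epoxy ketone diol
Product: 11 epoxy ketone 2,14,16-triacetate, via methoxy hydroperoxide 9 (not isolated), via peracetate 10 (not isolated)
Conditions: O3, CH2Cl2–MeOH, −78 °C; then Ac2O, Et3N, DMAP, 0 to 40 °C
Reagents that add atoms: ozone [O-][O+]=O; methanol CO; acetic anhydride CC(=O)OC(C)=O
Why: ozonolysis of the only electron-rich alkene followed by Criegee rearrangement, in which C14 migrates to oxygen with retention, gives the 14-acetate trans to Me-15, and the same Ac2O acetylates the C2 and C16 hydroxyls.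

Step 8
Reactants: 11 epoxy ketone triacetate
Product: 13 allylic alcohol (C12–OH on the Me-15 face, C10=C11; 2,14,16-triacetate; 5-bromide), via epoxy hydrazone 12 (not isolated)
Conditions: N2H4·H2O, AcOH (cat.), MeOH, 0 °C to rt, short contact time
Reagents that add atoms: none
Why: Wharton transposition (hydrazone formation, epoxide opening, loss of N2) moves the alkene to C10=C11 and leaves the C12–O bond untouched, so the hydroxyl stays on the Me-15 face.

Step 9
Reactants: 13 allylic alcohol triacetate; 14 4-(chloroacetyl)morpholine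
Product: 16 C12 O-(2-morpholino-2-oxoethyl) ether 2,14,16-triol (5-bromide), via ether triacetate 15 (not isolated)
Conditions: NaH, Bu4NI (cat.), THF, 0 °C to rt; then K2CO3 (cat.), MeOH, rt
Reagents that add atoms: none
Why: Williamson etherification of the only free hydroxyl, followed in the same flask by base-catalysed methanolysis of the three acetates, which are no longer needed and would not survive the next strong-base steps.

Step 10
Reactants: 16 bromo triol ether
Product: 17 (4E)-diene triol ether (vinyl on C5, cis to C3)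
Conditions: CH2=CHSnBu3, Pd(PPh3)4, CuI, CsF, DMF, 45 °C
Reagents that add atoms: tributyl(vinyl)stannane C=C[Sn](CCCC)(CCCC)CCCC
Why: Stille coupling at zerovalent palladium proceeds with retention of the vinyl bromide geometry, and the free C16 hydroxyl avoids the β-acetoxy elimination that an allylic acetate would invite.

Step 11
Reactants: 17 diene triol ether
Product: 18 (9R,10S)-9-hydroxy morpholine amide (C9 on C10 cis to Me-15, C11=C12; 2,14,16-triol)
Conditions: LiN(i-Pr)2 (5 equiv), THF, −78 to −20 °C
Reagents that add atoms: none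
Why: [2,3]-Wittig rearrangement of the amide enolate is suprafacial, so C9 bonds to C10 on the face that carried the C12 oxygen (10S), and the amide group sits exo, away from quaternary C1, in the envelope transition state (9R).

Step 12
Reactants: 18 α-hydroxy morpholine amide
Product: 19 α-hydroxy vinyl ketone (C8 ketone bearing CH=CH2)
Conditions: CH2=CHMgBr (8 equiv), THF, −78 to 0 °C; cold aq. NH4Cl
Reagents that add atoms: vinylmagnesium bromide C=C[Mg]Br
Why: Weinreb-type ketone synthesis, in which the magnesium-chelated tetrahedral adduct of the morpholine amide resists a second addition and the four hydroxyls are simply carried as alkoxides.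

Step 13
Reactants: 20 propanoyl chloride; 21 2-(trimethylsilyl)ethanol
Product: 22 2-(trimethylsilyl)ethyl propanoate
Conditions: Et3N, DMAP (cat.), CH2Cl2, 0 °C
Reagents that add atoms: none
Why: simple acylation of the alcohol gives a propanoate whose ester can later be removed with fluoride in the presence of acetates.

Step 14
Reactants: 19 α-hydroxy vinyl ketone; 22 2-(trimethylsilyl)ethyl propanoate
Product: 24 pentaol ester (tertiary 8-OH, 8-vinyl, 17-CH(CH3)CO2CH2CH2SiMe3; C8 and C17 as in the target), via lithium enolate 23 (not isolated)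
Conditions: LiN(i-Pr)2, 22 (7 equiv), THF, −78 °C; then 19, −78 °C; AcOH quench at −78 °C
Reagents that add atoms: none
Why: kinetic 1,2-aldol addition through a Zimmerman–Traxler chair in which the C9 lithium alkoxide chelates the ketone (Cram chelate, attack anti to C10, setting C8), while the E(O)-enolate formed without HMPA places Me-18 to give 17R.

Step 15
Reactants: 24 pentaol ester
Product: 25 2,9,14,16-tetraacetate (tertiary 8-OH free)
Conditions: Ac2O, pyridine, DMAP (cat.), CH2Cl2, 0 °C to rt
Reagents that add atoms: acetic anhydride CC(=O)OC(C)=O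
Why: acylation of the primary and secondary hydroxyls only, since the tertiary allylic 8-OH is too hindered, and prompt acetylation of O9 blocks lactonisation onto the ester.

Step 16
Reactants: 25 triene tetraacetate
Product: 26 ten-membered (4E,6Z)-diene 2-(trimethylsilyl)ethyl ester
Conditions: second-generation Hoveyda–Grubbs catalyst RuCl2(H2IMes)(=CH-C6H4-2-O-i-Pr) (10 mol %), toluene (1 mM), 80 °C
Reagents that add atoms: none
Why: ene–diene ring-closing metathesis between the diene terminus and the vinyl carbinol, in which the trisubstituted C4=C5 bond is too hindered to compete and the ring strain of the ten-membered diene favours the cis C6=C7 bond.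

Step 17
Reactants: 26 macrocyclic ester
Product: 27 ten-membered (4E,6Z)-diene acid
Conditions: Bu4NF, THF, 0 °C; aq. NH4Cl
Reagents that add atoms: none
Why: fluoride-induced β-elimination of the 2-(trimethylsilyl)ethyl ester frees the acid without acid or hydroxide, so the acetates and the tertiary dienyl carbinol survive.

Step 18
Reactants: 27 diene acid
Product: 28 target CNP0290502.1
Conditions: Pd(O2CCF3)2 (10 mol %), 1,4-benzoquinone (2 equiv), LiO2CPr (0.5 equiv), PrCO2H–acetone 1:4, 23 °C, chloride-free
Reagents that add atoms: butanoic acid CCCC(=O)O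
Why: Proposed new method: intramolecular 1,4-butanoyloxy-lactonisation of a ten-membered 2-substituted cyclic 1,3-diene, in which divalent palladium binds C6=C7, the C19 carboxylate adds anti at C7 in a 5-exo sense (A(1,3) strain keeps the small 8-OH in the diene plane, so only the face giving 7S is reachable), the resulting η3-allylpalladium over C4–C6 lies on the opposite ring face, benzoquinone-induced cis migration of palladium-bound butanoate to the remote terminus C4 gives the trans-1,4 adduct (4R) with the ring-enforced 5Z alkene, and benzoquinone reoxidises zerovalent palladium; the closest known reaction type is the chloride-free trans-1,4-acetoxylactonisation of cyclohexadienyl- and cycloheptadienylacetic acids with Pd(OAc)2 and benzoquinone.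

## Compound list

1 | (S)-(+)-carvone, (5S)-2-methyl-5-(prop-1-en-2-yl)cyclohex-2-en-1-one | CC1=CC[C@@H](CC1=O)C(C)=C | starting material
2 | (5R)-6-(hydroxymethylidene)-2-methyl-5-(prop-1-en-2-yl)cyclohex-2-en-1-one (enol of 6-formylcarvone) | O=C1C(C)=CC[C@H](C(C)=C)C1=CO | intermediate
3 | (1R,6R)-1,3-dimethyl-2-oxo-6-(prop-1-en-2-yl)cyclohex-3-ene-1-carbaldehyde (methyl trans to isopropenyl) | O=C[C@@]1(C)[C@@H](C(C)=C)CC=C(C)C1=O | intermediate
4 | (Z)-2-bromobut-2-enal | C/C=C(\Br)C=O | starting material
5 | [(2-bromobuta-1,3-dien-1-yl)oxy](tert-butyl)dimethylsilane (C1=C2 geometry immaterial) | C=CC(Br)=CO[Si](C)(C)C(C)(C)C | intermediate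
6 | (2Z,5R)-2-bromo-5-[(1R,6R)-1,3-dimethyl-2-oxo-6-(prop-1-en-2-yl)cyclohex-3-en-1-yl]-5-hydroxypent-2-enal | O=C/C(Br)=C/C[C@@H](O)[C@@]1(C)[C@@H](C(C)=C)CC=C(C)C1=O | intermediate
7 | (5R,6R)-6-[(1R,3Z)-4-bromo-1,5-dihydroxypent-3-en-1-yl]-2,6-dimethyl-5-(prop-1-en-2-yl)cyclohex-2-en-1-one | OC/C(Br)=C/C[C@@H](O)[C@@]1(C)[C@@H](C(C)=C)CC=C(C)C1=O | intermediate
8 | epoxy ketone diol: 7 with an 11,12-epoxide on the Me-15 face (trans to isopropenyl) | OC/C(Br)=C/C[C@@H](O)[C@@]1(C)[C@@H](C(C)=C)C[C@@H]2O[C@]2(C)C1=O | intermediate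
9 | methoxy hydroperoxide: 8 with isopropenyl turned into C(CH3)(OCH3)OOH (both epimers at that carbon) | OC/C(Br)=C/C[C@@H](O)[C@@]1(C)[C@@H](C(C)(OC)OO)C[C@@H]2O[C@]2(C)C1=O | intermediate
10 | peracetate: 9 with O2-acetyl, O16-acetyl and OO-acetyl groups | CC(=O)OC/C(Br)=C/C[C@@H](OC(C)=O)[C@@]1(C)[C@@H](C(C)(OC)OOC(C)=O)C[C@@H]2O[C@]2(C)C1=O | intermediate
11 | epoxy ketone triacetate: 11,12-epoxide (Me-15 face), C10 ketone, (2R)-OAc, 14-OAc trans to Me-15, 16-OAc, (4Z)-5-bromo | CC(=O)OC/C(Br)=C/C[C@@H](OC(C)=O)[C@@]1(C)[C@@H](OC(C)=O)C[C@@H]2O[C@]2(C)C1=O | intermediate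
12 | C10 hydrazone of 11 | CC(=O)OC/C(Br)=C/C[C@@H](OC(C)=O)[C@@]1(C)[C@@H](OC(C)=O)C[C@@H]2O[C@]2(C)C1=NN | intermediate
13 | allylic alcohol: C12–OH on the Me-15 face, C10=C11, 2,14,16-triacetate, (4Z)-5-bromo | CC(=O)OC/C(Br)=C/C[C@@H](OC(C)=O)[C@@]1(C)[C@@H](OC(C)=O)C[C@H](O)C(C)=C1 | intermediate
14 | 4-(chloroacetyl)morpholine | O=C(CCl)N1CCOCC1 | starting material
15 | C12 O-(2-morpholino-2-oxoethyl) ether of 13 | CC(=O)OC/C(Br)=C/C[C@@H](OC(C)=O)[C@@]1(C)[C@@H](OC(C)=O)C[C@H](OCC(=O)N2CCOCC2)C(C)=C1 | intermediate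
16 | 15 with the three acetates removed (2,14,16-triol, 5-bromide) | OC/C(Br)=C/C[C@@H](O)[C@@]1(C)[C@@H](O)C[C@H](OCC(=O)N2CCOCC2)C(C)=C1 | intermediate
17 | 16 with vinyl in place of bromine ((4E)-diene, C3 cis to vinyl) | OC/C(C=C)=C/C[C@@H](O)[C@@]1(C)[C@@H](O)C[C@H](OCC(=O)N2CCOCC2)C(C)=C1 | intermediate
18 | (9R,10S)-9-hydroxy morpholine amide: C9 on C10 cis to Me-15, C11=C12, 2,14,16-triol, (4E)-diene | OC/C(C=C)=C/C[C@@H](O)[C@@]1(C)[C@@H](O)CC=C(C)[C@@H]1[C@@H](O)C(=O)N2CCOCC2 | intermediate
19 | α-hydroxy vinyl ketone: 18 with C8(=O)–CH=CH2 in place of the amide | OC/C(C=C)=C/C[C@@H](O)[C@@]1(C)[C@@H](O)CC=C(C)[C@@H]1[C@@H](O)C(=O)C=C | intermediate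
20 | propanoyl chloride | CCC(Cl)=O | starting material
21 | 2-(trimethylsilyl)ethanol | OCC[Si](C)(C)C | starting material
22 | 2-(trimethylsilyl)ethyl propanoate | CCC(=O)OCC[Si](C)(C)C | intermediate
23 | lithium E(O)-enolate of 22 (methyl trans to OLi) | C/C=C(/O[Li])OCC[Si](C)(C)C | intermediate
24 | pentaol ester: tertiary 8-OH, 8-vinyl, (17R)-CH(CH3)CO2CH2CH2SiMe3; C8 arranged as in the target | OC/C(C=C)=C/C[C@@H](O)[C@@]1(C)[C@@H](O)CC=C(C)[C@@H]1[C@@H](O)[C@@](O)(C=C)[C@@H](C)C(=O)OCC[Si](C)(C)C | intermediate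
25 | 2,9,14,16-tetraacetate of 24 | CC(=O)OC/C(C=C)=C/C[C@@H](OC(C)=O)[C@@]1(C)[C@@H](OC(C)=O)CC=C(C)[C@@H]1[C@@H](OC(C)=O)[C@@](O)(C=C)[C@@H](C)C(=O)OCC[Si](C)(C)C | intermediate
26 | ten-membered (4E,6Z)-diene tetraacetate, 2-(trimethylsilyl)ethyl ester | CC(=O)OC/C1=C/C[C@@H](OC(C)=O)[C@@]2(C)[C@@H](OC(C)=O)CC=C(C)[C@@H]2[C@@H](OC(C)=O)[C@@](O)(/C=C\1)[C@@H](C)C(=O)OCC[Si](C)(C)C | intermediate
27 | ten-membered (4E,6Z)-diene tetraacetate acid | CC(=O)OC/C1=C/C[C@@H](OC(C)=O)[C@@]2(C)[C@@H](OC(C)=O)CC=C(C)[C@@H]2[C@@H](OC(C)=O)[C@@](O)(/C=C\1)[C@@H](C)C(O)=O | intermediate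
28 | CNP0290502.1, (1R,2R,4R,5Z,7S,8S,9R,10S,14S,17R)-2,9,14,16-tetraacetoxy-4-butanoyloxy-8-hydroxybriara-5,11-dien-19,7-olide | CCCC(=O)O[C@@H]1C[C@@H](OC(C)=O)[C@@]2(C)[C@@H](OC(C)=O)CC=C(C)[C@@H]2[C@@H](OC(C)=O)[C@@]2(O)[C@H](/C=C\1COC(C)=O)OC(=O)[C@@H]2C | target

## Step count

Total steps: 18. Longest linear sequence: 16 (steps 1, 2, 4–12, 14–18).

## Three steps most likely to fail

**Step 18 (proposed new oxylactonisation).** The risks are π–σ–π isomerisation of the allylpalladium in the flexible ring (giving the 5E alkene or the C4 epimer), attack on the wrong C7 face, and competing 1,2-addition. The fallback uses known chemistry and sets out from 27. PhSeCl in CH2Cl2 at −78 °C gives, by anti selenolactonisation, the 7,19-lactone with the phenylselanyl group on C6, selenolactone F4. Oxidation with H2O2 and pyridine forms the selenoxide, whose [2,3]-sigmatropic shift carries oxygen suprafacially to C4 and, after hydrolysis of the selenenate, gives the 4-hydroxy-5-ene lactone, allylic alcohol F5. Butanoic anhydride with DMAP and pyridine acylates the secondary C4 hydroxyl only, and the route comes back at 28.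

**Step 16 (ring-closing metathesis).** The risks are that the vinyl group on the fully substituted C8 carbinol is too hindered, that oligomers form, or that the 6E isomer forms. The fallback sets out from 19 and closes the ring before C8 becomes quaternary. The same ruthenium catalyst joins the diene terminus to the vinyl ketone and gives the ten-membered (4E,6Z)-dienone, macrocyclic dienone F2. Chelation-controlled addition of enolate 23 to its C8 ketone gives the macrocyclic pentaol ester F3. Acetylation with Ac2O, pyridine and DMAP brings the route back at 26.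

**Step 4 (vinylogous Mukaiyama aldol).** The risks are α- instead of γ-attack of the new bromo dienol ether, a TiCl4-promoted carbonyl-ene reaction of the aldehyde with the neighbouring isopropenyl group, and loss of chelate control. The fallback sets out from 3 and builds the chain in two stages. TiCl4-chelated Mukaiyama aldol with trimethyl(vinyloxy)silane gives the (3R)-3-hydroxy aldehyde, β-hydroxy aldehyde F1. Wittig olefination with Ph3P=C(Br)CHO in toluene at 80 °C then gives the (Z)-2-bromo enal, and the route comes back at 6.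

## Further compounds

F1 | step 4 | (3R)-3-[(1R,6R)-1,3-dimethyl-2-oxo-6-(prop-1-en-2-yl)cyclohex-3-en-1-yl]-3-hydroxypropanal | O=CC[C@@H](O)[C@@]1(C)[C@@H](C(C)=C)CC=C(C)C1=O
F2 | step 16 | ten-membered (4E,6Z)-dienone: C8 ketone, 2,9,14,16-tetraol | OC/C1=C/C[C@@H](O)[C@@]2(C)[C@@H](O)CC=C(C)[C@@H]2[C@@H](O)C(=O)/C=C\1
F3 | step 16 | macrocyclic pentaol 2-(trimethylsilyl)ethyl ester (26 without its four acetyl groups) | OC/C1=C/C[C@@H](O)[C@@]2(C)[C@@H](O)CC=C(C)[C@@H]2[C@@H](O)[C@@](O)(/C=C\1)[C@@H](C)C(=O)OCC[Si](C)(C)C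
F4 | step 18 | 6-(phenylselanyl) 7,19-lactone with C4=C5 retained (selenium anti to the lactone oxygen) | CC(=O)OC/C1=C/C[C@@H](OC(C)=O)[C@@]2(C)[C@@H](OC(C)=O)CC=C(C)[C@@H]2[C@@H](OC(C)=O)[C@@]3(O)[C@H]([C@@H]1[Se]c4ccccc4)OC(=O)[C@@H]3C
F5 | step 18 | 4-O-debutanoyl target (4R-hydroxy, 5Z) | O[C@@H]1C[C@@H](OC(C)=O)[C@@]2(C)[C@@H](OC(C)=O)CC=C(C)[C@@H]2[C@@H](OC(C)=O)[C@@]2(O)[C@H](/C=C\1COC(C)=O)OC(=O)[C@@H]2C
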